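## Retrosynthetic overview

1. Target 26 ← reagent-controlled reduction of the ring ketone (C4) of enedione 25 ← selenoxide dehydrogenation of 1,3-diketone 23.
2. Key step: the C6–C16 bond is made last among the ring bonds, by transannular 7-exo-trig addition of the C9–O–CH2 radical (from silylmethyl ether 22) to the macrocyclic 2-acylcyclohexenone; C9/C10 come from a Shi epoxide opened with inversion by Me3SiCH2OH.
3. The twelve-membered ring is closed at C5–C15 by a Nozaki–Hiyama–Kishi reaction of iodoenone aldehyde 18; C13/C14 come from a Sharpless epoxidation of a Z-allylic alcohol.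
4. C8–C9 is made by B-alkyl Suzuki coupling of vinyl cycloadduct 5 with dienyl iodide 11 (prenol + 1-bromobut-2-yne, then hydrozirconation/iodination).
5. Ring order: cyclohexene (asymmetric Diels–Alder of the Rawal diene with tiglic aldehyde, sets C1/C2) → the two oxiranes → twelve-membered carbocycle → oxepane.

Assumption: atom labels used only in this answer are ring C1 (quaternary, CH3 = C18), C2 (CH–CH3, C17), C3, C4 (carbinol), C5, C6; chain from C1: C7, C8, C9 (C–O, CH3 = C19), C10 (carbinol), C11, C12, C13 (oxirane C, CH3 = C20), C14 (oxirane CH), C15 (C=O, bonded to C5); C16 = OCH2 on C6.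

## Route

Step 1
Reactants: 1 (E)-4-(dimethylamino)but-3-en-2-one
Product: 2 (E)-3-(tert-butyldimethylsilyloxy)-N,N-dimethylbuta-1,3-dien-1-amine (Rawal diene)
Conditions: TBSOTf, Et3N, Et2O, 0 °C → rt
Reagents that add atoms: tert-butyldimethylsilyl trifluoromethanesulfonate, CC(C)(C)[Si](C)(C)OS(=O)(=O)C(F)(F)F
Why: Silyl triflate/amine soft enolisation of the vinylogous amide (O-silylation, then loss of a methyl proton) gives the 1-amino-3-siloxybutadiene; no stereocentre is formed and the E enamine geometry is kept.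

Step 2
Reactants: 2 Rawal diene; 3 (E)-2-methylbut-2-enal (tiglic aldehyde)
Product: 5 tert-butyl{[(3S,4R,5S)-3-(dimethylamino)-4-ethenyl-4,5-dimethylcyclohex-1-en-1-yl]oxy}dimethylsilane, via cycloadduct aldehyde 4 (not isolated)
Conditions: 1-naphthyl-TADDOL (20 mol%, enantiomer giving 4 as drawn), toluene, −40 °C; then Ph3P=CH2 (from Ph3PCH3Br, KOtBu, THF), −40 → 0 °C
Reagents that add atoms: methyltriphenylphosphonium bromide, C[P+](c1ccccc1)(c1ccccc1)c1ccccc1.[Br-]
Why: Hydrogen-bond-catalysed asymmetric Diels–Alder reaction followed by Wittig methylenation: suprafacial endo addition to the E-enal puts the C17 and C18 methyls cis (C1/C2 relative configuration), the TADDOL-bound aldehyde is attacked on one face (absolute configuration), and the ylide turns the neopentyl aldehyde into the C7=C8 vinyl group without touching the silyl enol ether.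

Step 3
Reactants: 6 3-methylbut-2-en-1-ol (prenol); 7 1-bromobut-2-yne
Product: 9 (Z)-3-methyloct-2-en-6-yn-1-ol, via dilithiated prenol 8 (not isolated)
Conditions: n-BuLi (2.2 equiv), TMEDA, Et2O/hexane, 0 °C → rt; then 7, −78 → 0 °C
Reagents that add atoms: none
Why: Alkoxide-directed allylic lithiation of prenol occurs at the methyl cis to the CH2OLi arm and SN2 alkylation of this dianion with the propargylic bromide gives the neryl-type alcohol, so the Z geometry of the later C13=C14 alkene comes from the directed metalation.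

Step 4
Reactants: 9 (Z)-3-methyloct-2-en-6-yn-1-ol
Product: 11 (2Z,6E)-7-iodo-3-methylocta-2,6-dien-1-ol, via alkenylzirconocene chloride 10 (not isolated)
Conditions: Cp2Zr(H)Cl (2.5 equiv), THF, rt → 40 °C; then I2, 0 °C
Reagents that add atoms: iodine, II
Why: Syn hydrozirconation of the alkyne (the hydroxyl is zirconated first, the trisubstituted alkene is inert) places zirconium on the less hindered methyl-bearing carbon after equilibration, and iodinolysis with retention gives the E-configured 2-iodoalkene.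

Step 5
Reactants: 5 vinyl cycloadduct; 11 (2Z,6E)-7-iodo-3-methylocta-2,6-dien-1-ol
Product: 14 (4R,5S)-4-[(3E,7Z)-9-hydroxy-3,7-dimethylnona-3,7-dien-1-yl]-4,5-dimethylcyclohex-2-en-1-one, via alkylborane 12 (not isolated), via coupled silyl enol ether 13 (not isolated)
Conditions: 9-BBN, THF, rt; then 11, PdCl2(dppf) (5 mol%), AsPh3, Cs2CO3, DMF/H2O, rt; then 1 M HCl, THF, 0 °C
Reagents that add atoms: none
Why: Anti-Markovnikov hydroboration of the only monosubstituted alkene, B-alkyl Suzuki–Miyaura coupling with retention of the vinyl iodide geometry (forms C8–C9 and fixes the E C9=C10 alkene), then acid hydrolysis of the silyl enol ether and E1cB loss of dimethylamine unveil the cyclohexenone; no stereocentre is touched.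

Step 6
Reactants: 14 enone dienol
Product: 15 (1R,2S,13R,14S)-13,14-epoxide of 14, i.e. (4R,5S)-4-{(3E)-6-[(2R,3S)-3-(hydroxymethyl)-2-methyloxiran-2-yl]-3-methylhex-3-en-1-yl}-4,5-dimethylcyclohex-2-en-1-one
Conditions: Ti(OiPr)4 (10 mol%), L-(+)-diethyl tartrate (12 mol%), t-BuOOH, 4 Å MS, CH2Cl2, −20 °C
Reagents that add atoms: tert-butyl hydroperoxide, CC(C)(C)OO
Why: Sharpless asymmetric epoxidation is specific for the allylic alcohol alkene, is stereospecific (Z alkene gives the cis oxirane) and with L-(+)-tartrate delivers oxygen to the face that gives the (13R,14S) epoxy alcohol, as for nerol.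

Step 7
Reactants: 15 epoxy alcohol
Product: 16 (1R,2S,9R,10R,13R,14S)-bis-epoxide (9,10- and 13,14-oxiranes, C15 = CH2OH, cyclohexenone intact)
Conditions: Shi ketone (D-fructose-derived, 30 mol%), KHSO5 (as 2KHSO5·KHSO4·K2SO4), K2CO3, Bu4NHSO4, MeCN/CH2(OMe)2/aq. Na2B4O7, 0 °C
Reagents that add atoms: potassium peroxymonosulfate, [K+].[O-]S(=O)(=O)OO
Why: Shi asymmetric epoxidation (chiral dioxirane, spiro transition state) attacks the only electron-rich alkene left and converts the E-trisubstituted olefin into the (9R,10R)-oxirane under catalyst control, the enone alkene being too electron-poor to react.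

Step 8
Reactants: 16 bis-epoxide
Product: 17 (1R,2S,9R,10R,13R,14S)-5-iodo derivative of 16 (2-iodocyclohex-2-enone)
Conditions: I2, pyridine, CH2Cl2, 0 °C → rt
Reagents that add atoms: iodine, II
Why: Johnson α-iodination of the cyclohexenone (pyridine conjugate addition, iodination of the enolate, elimination) puts iodine on C5 without affecting the oxiranes or the primary alcohol.

Step 9
Reactants: 17 iodoenone alcohol
Product: 18 (1R,2S,9R,10R,13R,14R)-iodoenone epoxy aldehyde (C15 = CHO)
Conditions: Dess–Martin periodinane, pyridine, CH2Cl2, 0 °C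
Reagents that add atoms: none
Why: Dess–Martin oxidation of the only hydroxyl gives the α,β-epoxy aldehyde under buffered conditions that do not epimerise C14.

Step 10
Reactants: 18 iodoenone epoxy aldehyde
Product: 19 (1R,2S,9R,10R,13R,14S)-macrocyclic hydroxy enone (C5–C15 bond, C15 carbinol as both epimers)
Conditions: CrCl2 (10 equiv), NiCl2 (5 mol%), DMSO/THF, 2 mM, rt
Reagents that add atoms: none
Why: Intramolecular Nozaki–Hiyama–Kishi reaction: nickel-mediated insertion into the C5–I bond, transmetalation to trivalent chromium and addition to the aldehyde close the twelve-membered ring at high dilution; both carbinol epimers are carried on because C15 is oxidised next.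

Step 11
Reactants: 19 macrocyclic hydroxy enone
Product: 20 (1R,2S,9R,10R,13R,14R)-macrocyclic 2-acylcyclohex-2-enone (C4 and C15 ketones, C5=C6–H)
Conditions: Dess–Martin periodinane, pyridine, CH2Cl2, 0 °C
Reagents that add atoms: none
Why: Dess–Martin oxidation of the only free hydroxyl gives the cross-conjugated 2-acylcyclohexenone, a doubly activated radical acceptor at C6, which is used without storage.

Step 12
Reactants: 20 macrocyclic 2-acylcyclohexenone; 21 (trimethylsilyl)methanol
Product: 22 (1R,2S,9S,10R,13R,14R)-9-[(trimethylsilyl)methoxy]-10-hydroxy enedione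
Conditions: 21 (5 equiv), BF3·OEt2 (0.3 equiv), CH2Cl2, −78 → −40 °C
Reagents that add atoms: none
Why: Lewis-acid-catalysed alcoholysis of the trialkyl oxirane (borderline SN2 epoxide opening) occurs at the tertiary carbon C9 with inversion, giving the (9S) ether and the (10R) alcohol, while the α,β-epoxy ketone is deactivated toward ionisation and stays intact.

Step 13
Reactants: 22 silylmethyl ether
Product: 23 (1R,2S,6S,9S,10R,13R,14R)-oxepane-bridged 1,3-diketone (C6–C16 bond, cis ring fusion, C5 epimers in equilibrium with the enol)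
Conditions: 9-mesityl-10-methylacridinium perchlorate (5 mol%), MeCN/MeOH 9:1, 450 nm LEDs, 2 mM, rt
Reagents that add atoms: none
Why: Proposed new method: photoinduced one-electron oxidation of the α-silyl ether and methanol-assisted loss of the silyl group give the C9–O–CH2 radical, which the macrocycle holds under the ring and which adds transannularly (7-exo-trig) to C6 of the alkylidene 1,3-diketone, the stabilised 1,3-dicarbonyl radical then being reduced by the acridinyl radical and protonated; the closest known reaction type is the intermolecular photoredox Giese addition of alkoxymethyl radicals from α-silyl ethers to enones, and the new C6 centre is removed again in step 14.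

Step 14
Reactants: 23 oxepane-bridged 1,3-diketone
Product: 25 (1R,2S,9S,10R,13R,14R)-enedione (C4 ketone, tetrasubstituted C5=C6, oxepane, C10–OH, epoxy ketone), via selenide 24 (not isolated)
Conditions: PhSeCl, pyridine, CH2Cl2, 0 °C; then 30% H2O2, 0 °C → rt
Reagents that add atoms: none
Why: Selenenylation of the enolised 1,3-diketone at C5 from the open face and selenoxide syn-elimination (Reich-type dehydrogenation) toward the only β-hydrogen, H-6, regenerate the tetrasubstituted C5=C6 alkene.

Step 15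
Reactants: 25 enedione
Product: 26 target (1R,2S,4R,9S,10R,13R,14R)
Conditions: (S)-2-methyl-CBS-oxazaborolidine (20 mol%), catecholborane (3 equiv), toluene, −78 °C
Reagents that add atoms: none
Why: Corey–Bakshi–Shibata reduction: the oxazaborolidine binds the ring ketone C4, the only carbonyl with an unbranched CH2 flank (C15 lies between the tetrasubstituted alkene and the oxirane), and the (S)-catalyst delivers hydride to the face that gives the (4R) allylic alcohol.

## Compound list

1 | (E)-4-(dimethylamino)but-3-en-2-one | CN(C)/C=C/C(C)=O | starting material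
2 | (E)-3-(tert-butyldimethylsilyloxy)-N,N-dimethylbuta-1,3-dien-1-amine | CN(C)/C=C/C(=C)O[Si](C)(C)C(C)(C)C | intermediate
3 | (E)-2-methylbut-2-enal | C/C=C(\C)C=O | starting material
4 | (1R,2S,6S)-4-(tert-butyldimethylsilyloxy)-2-(dimethylamino)-1,6-dimethylcyclohex-3-ene-1-carbaldehyde | C[C@H]1CC(O[Si](C)(C)C(C)(C)C)=C[C@H](N(C)C)[C@]1(C)C=O | intermediate
5 | tert-butyl{[(3S,4R,5S)-3-(dimethylamino)-4-ethenyl-4,5-dimethylcyclohex-1-en-1-yl]oxy}dimethylsilane | C[C@H]1CC(O[Si](C)(C)C(C)(C)C)=C[C@H](N(C)C)[C@]1(C)C=C | intermediate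
6 | 3-methylbut-2-en-1-ol | CC(C)=CCO | starting material
7 | 1-bromobut-2-yne | CC#CCBr | starting material
8 | lithium (Z)-4-lithio-3-methylbut-2-en-1-olate | [Li]C/C(C)=C\CO[Li] | intermediate
9 | (Z)-3-methyloct-2-en-6-yn-1-ol | CC#CCC/C(C)=C\CO | intermediate
10 | (2Z,6E)-7-[Cp2Zr(Cl)]-3-methylocta-2,6-dien-1-yl Cp2Zr(Cl) alkoxide | C/C(=C\CC/C(C)=C\CO[Zr](Cl)(C1C=CC=C1)C1C=CC=C1)[Zr](Cl)(C1C=CC=C1)C1C=CC=C1 | intermediate
11 | (2Z,6E)-7-iodo-3-methylocta-2,6-dien-1-ol | C/C(I)=C\CC/C(C)=C\CO | intermediate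
12 | 9-{2-[(1R,2S,6S)-4-(tert-butyldimethylsilyloxy)-2-(dimethylamino)-1,6-dimethylcyclohex-3-en-1-yl]ethyl}-9-borabicyclo[3.3.1]nonane | C[C@H]1CC(O[Si](C)(C)C(C)(C)C)=C[C@H](N(C)C)[C@]1(C)CCB1C2CCCC1CCC2 | intermediate
13 | (2Z,6E)-9-[(1R,2S,6S)-4-(tert-butyldimethylsilyloxy)-2-(dimethylamino)-1,6-dimethylcyclohex-3-en-1-yl]-3,7-dimethylnona-2,6-dien-1-ol | C[C@H]1CC(O[Si](C)(C)C(C)(C)C)=C[C@H](N(C)C)[C@]1(C)CC/C(C)=C/CC/C(C)=C\CO | intermediate
14 | (4R,5S)-4-[(3E,7Z)-9-hydroxy-3,7-dimethylnona-3,7-dien-1-yl]-4,5-dimethylcyclohex-2-en-1-one | C[C@H]1CC(=O)C=C[C@]1(C)CC/C(C)=C/CC/C(C)=C\CO | intermediate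
15 | (4R,5S)-4-{(3E)-6-[(2R,3S)-3-(hydroxymethyl)-2-methyloxiran-2-yl]-3-methylhex-3-en-1-yl}-4,5-dimethylcyclohex-2-en-1-one | C[C@H]1CC(=O)C=C[C@]1(C)CC/C(C)=C/CC[C@@]1(C)O[C@H]1CO | intermediate
16 | (1R,2S,9R,10R,13R,14S)-bis-epoxide of 14 (9,10- and 13,14-oxiranes, C15 = CH2OH) | C[C@H]1CC(=O)C=C[C@]1(C)CC[C@@]2(C)O[C@@H]2CC[C@@]1(C)O[C@H]1CO | intermediate
17 | (1R,2S,9R,10R,13R,14S)-5-iodo bis-epoxide (2-iodocyclohex-2-enone, C15 = CH2OH) | C[C@H]1CC(=O)C(I)=C[C@]1(C)CC[C@@]2(C)O[C@@H]2CC[C@@]1(C)O[C@H]1CO | intermediate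
18 | (1R,2S,9R,10R,13R,14R)-5-iodo bis-epoxide aldehyde (C15 = CHO) | C[C@H]1CC(=O)C(I)=C[C@]1(C)CC[C@@]2(C)O[C@@H]2CC[C@@]1(C)O[C@H]1C=O | intermediate
19 | (1R,2S,9R,10R,13R,14S)-macrocyclic hydroxy enone (C5–C15 bond; C15 carbinol, both epimers) | C[C@H]1CC(=O)C2=C[C@]1(C)CC[C@@]3(C)O[C@@H]3CC[C@@]1(C)O[C@H]1C2O | intermediate
20 | (1R,2S,9R,10R,13R,14R)-macrocyclic 2-acylcyclohex-2-enone (C4 and C15 ketones, both oxiranes) | C[C@H]1CC(=O)C2=C[C@]1(C)CC[C@@]3(C)O[C@@H]3CC[C@@]1(C)O[C@H]1C2=O | intermediate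
21 | (trimethylsilyl)methanol | C[Si](C)(C)CO | starting material
22 | (1R,2S,9S,10R,13R,14R)-9-[(trimethylsilyl)methoxy]-10-hydroxy macrocyclic enedione | C[C@H]1CC(=O)C2=C[C@]1(C)CC[C@](C)(OC[Si](C)(C)C)[C@H](O)CC[C@@]1(C)O[C@H]1C2=O | intermediate
23 | (1R,2S,6S,9S,10R,13R,14R)-oxepane-bridged 1,3-diketone (C16 on C6 cis to C7; C5 epimerisable, largely enolised) | C[C@H]1CC(=O)C2[C@@H]3CO[C@@](C)(CC[C@@]31C)[C@H](O)CC[C@@]1(C)O[C@H]1C2=O | intermediate
24 | C5-phenylselanyl derivative of 23 (selenium cis to H-6) | C[C@H]1CC(=O)[C@@]2([Se]c4ccccc4)[C@@H]3CO[C@@](C)(CC[C@@]31C)[C@H](O)CC[C@@]1(C)O[C@H]1C2=O | intermediate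
25 | (1R,2S,9S,10R,13R,14R)-enedione (4-deoxy-4-oxo target) | C[C@H]1CC(=O)C2=C3CO[C@@](C)(CC[C@@]31C)[C@H](O)CC[C@@]1(C)O[C@H]1C2=O | intermediate
26 | CNP0316768.3, (1R,2S,4R,9S,10R,13R,14R) | C[C@H]1C[C@@H](O)C2=C3CO[C@@](C)(CC[C@@]31C)[C@H](O)CC[C@@]1(C)O[C@H]1C2=O | target

## Step count and risk

Total step count: 15. Longest linear sequence: 13 steps (1, 2, 5–15, or equally 3, 4, 5–15).

Three steps most likely to fail:

**Step 13 (transannular radical cyclisation).** The alkoxymethyl radical may be reduced or undergo hydrogen transfer before it reaches C6, and the preceding alcoholysis of one of two oxiranes beside the enedione is also delicate. The fallback sets out from 20 and comes back at 25, reversing the order of the two bond formations. Compound 20 is irradiated (390 nm) with (Bu4N)4W10O32 in MeCN/MeOH so that the hydroxymethyl radical from methanol adds intermolecularly to C6, giving the C6-hydroxymethyl 1,3-diketone F1. PhSeCl/pyridine gives the C5 selenide F2 and H2O2 the hydroxymethyl enedione F3. Camphorsulfonic acid at −20 °C then lets the C16 hydroxyl open the 9,10-oxirane at C9 (7-exo, inversion) to give 25. This last operation must be cold and short, because the free cis γ-hydroxy enone can close to a lactol and dehydrate to a furan.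

**Step 10 (Nozaki–Hiyama–Kishi macrocyclisation of an α-iodoenone).** Divalent chromium may simply reduce the C–I bond or attack the oxiranes. The fallback sets out from 16 and comes back at 20, replacing the organochromium addition by a thiolate-triggered Michael–aldol ring closure. Compound 16 is oxidised (Dess–Martin periodinane, pyridine) to the enone aldehyde F4. Me2AlSPh at −78 °C and high dilution adds thiolate to C6 and the aluminium enolate closes the twelve-membered ring by aldol addition to C15, giving the β-phenylsulfanyl ketol F5. A second Dess–Martin oxidation gives the sulfanyl diketone F6, which loses benzenethiol with Et3N to give 20.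

**Step 2 (asymmetric Diels–Alder with an α,β-disubstituted enal).** Tiglic aldehyde is a sluggish dienophile and the hydrogen-bond catalyst may give low enantioselectivity. The fallback sets out from 3 and comes back at 14, using a less basic diene with a Lewis-acid catalyst and a late oxidation to the enone. But-3-en-2-one F7 is converted (i-Pr3SiOTf, Et3N) into 2-(triisopropylsilyloxy)buta-1,3-diene F8. A triflimide-activated CBS-type oxazaborolidine catalyses its Diels–Alder reaction with 3 to give cycloadduct aldehyde F9, with the same C1/C2 configuration as 4. Wittig methylenation gives the vinyl silyl enol ether F10, 9-BBN gives alkylborane F11, and Suzuki coupling with 11 gives the coupled silyl enol ether F12. Saegusa oxidation with Pd(OAc)2 in MeCN then gives 14.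

Further compounds

F1 | step 13 | (1R,2S,9R,10R,13R,14R)-6-(hydroxymethyl) 1,3-diketone from 20 (C5, C6 as formed, both removed later) | C[C@H]1CC(=O)C2C(CO)[C@]1(C)CC[C@@]3(C)O[C@@H]3CC[C@@]1(C)O[C@H]1C2=O
F2 | step 13 | C5-phenylselanyl derivative of F1 | C[C@H]1CC(=O)C2([Se]c3ccccc3)C(CO)[C@]1(C)CC[C@@]3(C)O[C@@H]3CC[C@@]1(C)O[C@H]1C2=O
F3 | step 13 | (1R,2S,9R,10R,13R,14R)-6-(hydroxymethyl) enedione bis-epoxide | C[C@H]1CC(=O)C2=C(CO)[C@]1(C)CC[C@@]3(C)O[C@@H]3CC[C@@]1(C)O[C@H]1C2=O
F4 | step 10 | (1R,2S,9R,10R,13R,14R)-bis-epoxide enone aldehyde (16 with C15 = CHO) | C[C@H]1CC(=O)C=C[C@]1(C)CC[C@@]2(C)O[C@@H]2CC[C@@]1(C)O[C@H]1C=O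
F5 | step 10 | macrocyclic 6-(phenylsulfanyl) ketol (C5–C15 bond; C5, C6, C15 as formed) | C[C@H]1CC(=O)C2C(Sc3ccccc3)[C@]1(C)CC[C@@]3(C)O[C@@H]3CC[C@@]1(C)O[C@H]1C2O
F6 | step 10 | macrocyclic 6-(phenylsulfanyl) 1,3-diketone | C[C@H]1CC(=O)C2C(Sc3ccccc3)[C@]1(C)CC[C@@]3(C)O[C@@H]3CC[C@@]1(C)O[C@H]1C2=O
F7 | step 2 | but-3-en-2-one | CC(=O)C=C
F8 | step 2 | 2-(triisopropylsilyloxy)buta-1,3-diene | C=CC(=C)O[Si](C(C)C)(C(C)C)C(C)C
F9 | step 2 | (1S,6S)-1,6-dimethyl-4-(triisopropylsilyloxy)cyclohex-3-ene-1-carbaldehyde | C[C@H]1CC(O[Si](C(C)C)(C(C)C)C(C)C)=CC[C@]1(C)C=O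
F10 | step 2 | {[(4R,5S)-4-ethenyl-4,5-dimethylcyclohex-1-en-1-yl]oxy}triisopropylsilane | C[C@H]1CC(O[Si](C(C)C)(C(C)C)C(C)C)=CC[C@]1(C)C=C
F11 | step 2 | 9-{2-[(1S,6S)-1,6-dimethyl-4-(triisopropylsilyloxy)cyclohex-3-en-1-yl]ethyl}-9-borabicyclo[3.3.1]nonane | C[C@H]1CC(O[Si](C(C)C)(C(C)C)C(C)C)=CC[C@]1(C)CCB1C2CCCC1CCC2
F12 | step 2 | (2Z,6E)-9-[(1S,6S)-1,6-dimethyl-4-(triisopropylsilyloxy)cyclohex-3-en-1-yl]-3,7-dimethylnona-2,6-dien-1-ol | C[C@H]1CC(O[Si](C(C)C)(C(C)C)C(C)C)=CC[C@]1(C)CC/C(C)=C/CC/C(C)=C\CO
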